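| flask | starting material | coupling partner | temperature | remark | time |
|---|---|---|---|---|---|
| theta | 3.8 mM | 18.9 mM | 28 °C | run made earlier |  |
| eta | 10 mM | 18.9 mM | 44 °C | run made earlier |  |
| gamma | 16 mM | 18.9 mM | 28 °C | run made earlier |  |
| south-east | 18 mM | 18.9 mM |  | at 20 °C until 10 min, from then on at 50 °C | 50 min |
| south-west | 5.0 mM | 18.9 mM |  | at 50 °C throughout | 15 min |

| run | time / min | target / % | starting material / % |
|---|---|---|---|
| theta | 4.00 | 3.5 | 10.2 |
| theta | 8.00 | 14.1 | 1.2 |
| theta | 15.0 | 33.5 | 0.2 |
| theta | 25.0 | 55.2 | 0.1 |
| theta | 50.0 | 76.7 | 0.8 |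
| eta | 3.00 | 38.1 | 2.5 |
| eta | 6.00 | 67.9 | 0.6 |
| eta | 10.0 | 78.9 | 0 |
| eta | 12.0 | 80.0 | 0.4 |
| eta | 15.0 | 80.9 | 0.8 |
| gamma | 10.0 | 17.4 | 8.6 |
| gamma | 20.0 | 42.8 | 2.0 |
| gamma | 30.0 | 60.1 | 0.1 |
| gamma | 40.0 | 69.6 | 0 |
| gamma | 50.0 | 76.2 | 0.8 |

(scatter of a reading: 0.5 percentage points)



- which one finishes higher in amount of target, in percent of the starting material charged ("neither" within 2 percentage points) (south-east / south-west / neither)
- amount of target at the end, in percent of the starting material charged, south-east
- amount of target at the end, in percent of the starting material charged, south-west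

**First instants.** Theta shows the pace: at 4.00 min starting material is down to 10.2%, yet target stands at 3.5%. Count the remainder, 86.3%, as unread material that has left starting material without being target.

**The middle.** Now watch c(target) climb out of that remainder. At 28 °C the last readings lie close: theta and gamma, at 3.8 mM and 16 mM, read 76.7% and 76.2% at 50.0 min. Eta, at 44 °C and 10 mM, reads 67.9% at 6.00 min, but theta, at 28 °C and 3.8 mM, reads 14.1% at 8.00 min.

**The end.** Read eta's last point and divide target by what has left starting material: 81.6%. Call this the end share, a reading with its scatter. Eta's last two target readings differ by 0.9 percentage points, so treat eta as nearly flat by its last reading.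

**My reckoning.** Assume the end share belongs to the last temperature and not to the path, which is thermodynamic control. Both flasks end at 50 °C, hotter than eta. South-west has 15 min there, about the length of eta's run, and south-east has 40.0 min, so expect both to reach their plateau. Expect about 81.6% in each, and so neither ahead.

**The forecast.** It says south-east, with 83.5% for south-east and 79.5% for south-west, on the ground that “a parallel loss grows with temperature”. For south-east it stands 1.9 points above my reckoning.

**The result.** South-east gives 80.2% and south-west 80.2%, so the answer is neither. In south-east, changing the temperature programme alone to that of south-west moves target by 0.0069 points. My expected 81.6% stands 1.4 points above the south-west figure.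

    intermediate B ⇌ target (K = 5.50, k = 0.00140 s⁻¹, Ea = 83.0 kJ mol⁻¹, ΔH = −8.00 kJ mol⁻¹)
    intermediate A → intermediate B (k = 3.30 × 10⁻⁴ s⁻¹, Ea = 99.0 kJ mol⁻¹)
    starting material + coupling partner → intermediate A (k = 0.300 L mol⁻¹ s⁻¹, Ea = 59.0 kJ mol⁻¹)
    (constants at 20 °C)

**One neighbour.** Take south-west with 4.7 mM of coupling partner, less than the 5.0 mM of starting material, so the partner, at 0.940 equiv, is the limiting reagent. At the end of this neighbour flask, 5.0% of the partner's charge and 11% of the starting material charged remain. Multiply the end share by the part that left starting material: 72.6%. This neighbour flask gives 71.0% of target.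

The runs come from a simulation from invented constants.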